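**Two questions.** Two ratios of target to isomer of the product are asked of this flask, one very early and one late.

in all of them: starting material 2.0 × 10⁻⁴ M; free catalyst 0.10 µM; stray impurity 0.012 µM
- north: other conformer 0.034 mM; protic impurity 0.040 mM; run made earlier
- south: other conformer 0.075 mM; protic impurity 0.040 mM; run made earlier
- flask: other conformer 0.0500 mM; protic impurity 0.0400 mM; time 50 min

| run | time / min | target / % | isomer of the product / % |
|---|---|---|---|
| north | 2.00 | 82.8 | 13.3 |
| north | 6.00 | 81.5 | 13.3 |
| north | 12.0 | 82.1 | 14.4 |
| north | 15.0 | 82.0 | 14.5 |
| north | 25.0 | 82.8 | 12.7 |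
| north | 30.0 | 82.3 | 14.2 |
| north | 40.0 | 82.8 | 11.7 |
| south | 3.00 | 71.2 | 23.3 |
| south | 5.00 | 73.1 | 24.3 |
| south | 8.00 | 71.5 | 24.2 |
| south | 12.0 | 70.0 | 23.2 |
| south | 15.0 | 72.3 | 22.2 |
| south | 25.0 | 71.1 | 21.7 |
| south | 40.0 | 73.1 | 23.4 |

(each reading ± 1 percentage point)

- ratio of target to isomer of the product at 0.40 s
- ratio of target to isomer of the product at 50 min



**Zero of scale.** The flask holds 4.00 parts of starting material to one of other conformer. This charge ratio is what a catalyst without preference gives as target over isomer at the first instant, so we read every ratio against it.

**Late rung.** In the readings, north holds a ratio of 6.12 from 2.00 min to 40.0 min and south 3.09, both flat within the scatter. Against their own charge ratios these stand at 1.04 and 1.16. The mean of the two, applied to this flask, gives us 4.40 at 50 min.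

**Early rung.** At 0.40 s we have no reading, since the earliest comes 300 times later. The plateaus of north and south show where these two runs stand, not the order of getting there. So we commit to the zero itself, 4.00, with a wide margin.

**The forecast.** It gives 4.4 at 50 min, from a linear fit of the plateaus, and 4.4 at 0.40 s, with the warning that “unequal reactivity could shift it considerably”. That is the same as ours late but higher early.

**The flask.** It gives 1.42 at 0.40 s and 4.35 at 50 min.

    starting material ⇌ other conformer (K = 0.170, k = 0.00266 s⁻¹)
    starting material + free catalyst → free catalyst + target (k = 4.98 × 10⁵ M⁻¹ s⁻¹)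
    free catalyst + other conformer → free catalyst + isomer of the product (k = 1.44 × 10⁶ M⁻¹ s⁻¹)
    free catalyst + stray impurity → spent catalyst (k = 3.01 × 10⁸ M⁻¹ s⁻¹)
    other conformer + protic impurity → quenched substrate (k = 993 M⁻¹ s⁻¹)

In this flask, half of the turnover to isomer of the product up to 50 min is done by 0.0880 min, earlier than the first reading of the north run. In this flask the early ratio lies below the charge ratio of 4.00 by a factor of 2.82, a selectivity factor favouring the other conformer. A neighbour flask charged with 3.0 × 10⁻⁵ M of other conformer has a charge ratio of 6.67 and an early ratio of 2.36, which is again a factor of 2.82.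

The earlier runs and the new flask stem from a simulated flask for substances that don't exist, noise included.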